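The product of this flask shows as two peaks, target and isomer of the product, and their sum says how far the reaction has gone. Find which given numbers that sum depends on before reading any value from it.

| setting | south | north | flask |
|---|---|---|---|
| starting material | 0.068 M | 0.068 M | 0.068 M |
| coupling partner | 0.068 M (fed, over 40 min) | 0.068 M (fed, over 40 min) | 0.0680 M (fed, over 40 min) |
| free catalyst | 0.12 mM | 0.12 mM | 0.12 mM |
| impurity | 33 µM | 22 µM | 33 µM |
| remark | the very flask that is asked about, followed so far; the fed solution adds 1.0 times the starting volume | run made earlier; the fed solution adds 1.0 times the starting volume | the fed solution adds 1.0 times the starting volume |
| time |  |  | 8.0 d |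

| run | time / d | starting material / % | target / % | isomer of the product / % |
|---|---|---|---|---|
| south | 0.208 | 46.8 | 27.9 | 25.5 |
| south | 0.333 | 44.6 | 27.0 | 28.1 |
| south | 0.625 | 44.7 | 26.9 | 28.8 |
| south | 1.25 | 44.8 | 27.2 | 28.2 |
| south | 2.50 | 44.5 | 27.1 | 28.7 |
| north | 0.417 | 45.1 | 27.6 | 28.1 |
| north | 0.833 | 44.6 | 27.0 | 27.8 |
| north | 1.67 | 44.7 | 26.7 | 28.4 |
| north | 3.00 | 44.6 | 26.9 | 28.7 |
| north | 6.00 | 44.7 | 26.9 | 28.0 |

(each reading ± 0.3 percentage points)

* which holds at 8.0 d: what has brought the reaction to rest, or that it has not come to rest (all of the starting material has reacted / it is still moving / forward and back rates have come level / no working catalyst is left / the coupling partner has run out first)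
* share of the starting material used up at 8.0 d
* target at 8.0 d, in percent of the starting material charged
* isomer of the product at 8.0 d, in percent of the starting material charged
* amount of target if the flask were left three thousand times as long, in percent of the starting material charged

- charges are per starting volume, the dose included; the dosed solution carries all of it
- the numbers in the tables scatter with a standard deviation of 0.3 percentage points
- the reaction counts as stopped when no species that holds the starting material changes by six tenths of a point or more over the second half of the time

1. Test the impurity. South had 33 µM and north 22 µM, yet their last readings of starting material differ by 0.2 percentage points, with a scatter of 0.3 points. Count turnovers as well: even if each impurity took one catalyst, south would lose 27.5% of its free catalyst. An error in this charge can therefore pass.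

2. Test the time. North reads 44.6% of starting material at 0.833 d and 44.7% at 6.00 d, so an error in the time shows nothing over that span. The asked 8.0 d lies past it.

3. Test the charges. Take each product to hold one starting material and one coupling partner; then the charges enter the count of what is left. Here they are equal, so the two fractions left are equal too.

4. Now read the number. Define the balance number, an equilibrium quotient in fractions of the charge, as the product's fraction of the starting material charged, divided by the fraction of starting material left and by the fraction of coupling partner left. The last readings of both runs give 44.6% left and 55.4% product, so the balance number is 2.78. The flask repeats south's recipe, so I expect that same rest, with 55.4% used up.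

5. The forecast says: forward and back rates have come level, with 55.3% used up, 27% target, 28.3% isomer, and 27% target at the long time. Its ground: “A composition independent of impurity, reached well after dosing ends, points to a true equilibrium”.

6. The flask gives: forward and back rates have come level, with 55.4% used up. Target stands at 27.0% at 8.0 d, and at 27.0% at the long time. The isomer of the product stands at 28.4% at 8.0 d.

    starting material + coupling partner ⇌ target (K = 40.0 M⁻¹, k = 0.370 M⁻¹ min⁻¹)
    starting material + coupling partner ⇌ isomer of the product (K = 42.0 M⁻¹, k = 0.0280 M⁻¹ min⁻¹)
    target + free catalyst ⇌ isomer of the product + free catalyst, rate k3*[free catalyst]*[target] forward; the back reaction follows from the equilibrium constant (k = 130 M⁻¹ min⁻¹)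
    free catalyst + impurity → spent catalyst (k = 1.30 × 10⁵ M⁻¹ min⁻¹)

The end values of this flask put the balance number at 2.79. Carry 2.78 to the neighbouring flask with 0.017 M of starting material, where coupling partner and feed volume stay as in the recipe. Starting material, now less than the coupling partner, is the limiting reagent. The fraction of coupling partner left is therefore one minus 0.250 times the product's fraction. Solving for that fraction gives 69.7% used up. The simulated neighbour uses up 69.7%, leaving 82.6% of its coupling partner, and holds 34.0% target and 35.7% isomer.

The numbers in the tables come from a simulation on assumed constants.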